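**Plan**

1. Retrosynthesis first cuts the C6–prenyl bond (aromatic Claisen of a 7-O-(1,1-dimethylallyl) ether), then the C2–H/C3–H pair and the two O-benzyl groups. This leads back to a 5,7-bis(benzyloxy)-2,3-dimethylchromone carrying the complete C8 side chain.
2. The pyranone ring is cut at C8a–O1, C4a–C4 and O1–C2, giving an aryne and (E)-3-methoxy-2-methylbut-2-enoic acid. The enabling feature is that C8a (oxygen) and C4a (acyl) are adjacent carbons of the fully substituted benzene ring, flanked by the C5 oxygen and the C8 branch, which is the pattern a 3-alkoxy-6-alkyl aryne gives when a carboxylate adds distal to the alkoxy group.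
3. The aryne precursor, an ortho-silyl aryl triflate, is cut at the aryl–C(branch) bond to 3,5-bis(benzyloxy)phenol and (E)-hex-2-enal. The phenol oxygen that directs silylation and annulation later leaves as triflate.
4. Forward, the benzene ring is bought; a dihydrocoumarin ring is formed and reopened to install the side chain; the pyranone ring closes in the key step; hydrogenation, debenzylation and prenylation finish the route.
5. The side-chain centre (R) comes from a chiral triazolium carbene in the annulation. C2 (R) and C3 (S), cis, come from catalyst-controlled syn addition of H2 to the chromone C2=C3 bond.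

Key step: step 7

Remark: compounds 1, 5, 9 and 17 are taken as commercial. For the two catalyst-controlled steps (3 and 8) the catalyst antipode that delivers the drawn configuration is the one meant; both antipodes of each catalyst are accessible.

**Route**

Step 1
Reactants: 1 3,5-bis(benzyloxy)phenol
Product: 2 3,5-bis(benzyloxy)-2-bromophenol
Conditions: NBS (1.0 equiv), CH2Cl2, −78 → 0 °C
Reagents that add atoms: N-bromosuccinimide, O=C1CCC(=O)N1Br
Why: Electrophilic aromatic bromination of the phloroglucinol-type ring, in which hydrogen-bonded delivery of bromine in a non-polar solvent at low temperature favours the carbon ortho to the free hydroxyl over the carbon between the two ethers.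

Step 2
Reactants: 2 3,5-bis(benzyloxy)-2-bromophenol
Product: 4 3,5-bis(benzyloxy)-2-(trimethylsilyl)phenol, via aryl trimethylsilyl ether 3 (not isolated)
Conditions: HMDS, THF, 70 °C, then evaporation; n-BuLi (1.1 equiv), THF, −100 → −78 °C; aq. NH4Cl
Reagents that add atoms: hexamethyldisilazane, C[Si](C)(C)N[Si](C)(C)C
Why: O-silylation followed by bromine–lithium exchange triggers the anionic 1,3 O→C silyl shift (retro-Brook rearrangement), the standard way to place a trimethylsilyl group ortho to a phenol oxygen.

Step 3
Reactants: 4 3,5-bis(benzyloxy)-2-(trimethylsilyl)phenol; 5 (E)-hex-2-enal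
Product: 6 (4R)-5,7-bis(benzyloxy)-4-propyl-8-(trimethylsilyl)-3,4-dihydro-2H-chromen-2-one
Conditions: N-mesityl triazolium chloride fused to cis-1-amino-2-indanol (10 mol %), K2CO3 (20 mol %), 3,3',5,5'-tetra-tert-butyldiphenoquinone (1.2 equiv), PhMe, 23 °C
Reagents that add atoms: none
Why: Oxidative N-heterocyclic carbene catalysis turns the enal into a chiral α,β-unsaturated acyl azolium that the electron-rich phenol attacks through its free ortho carbon (Coates–Claisen-type annulation) before lactonisation releases the carbene, the indanol-fused backbone shielding one face of the β-carbon so that C4 is set as R.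

Step 4
Reactants: 6 (4R)-5,7-bis(benzyloxy)-4-propyl-8-(trimethylsilyl)-3,4-dihydro-2H-chromen-2-one
Product: 8 methyl (R)-3-[2,4-bis(benzyloxy)-6-(trifluoromethylsulfonyloxy)-5-(trimethylsilyl)phenyl]hexanoate, via ring-opened sodium phenoxide 7 (not isolated)
Conditions: NaOMe (1.0 equiv), MeOH–THF, 0 °C, then evaporation; PhNTf2 (1.2 equiv), THF–DMF, 0 → 23 °C
Reagents that add atoms: sodium methoxide, [Na+].[O-]C; N-phenylbis(trifluoromethanesulfonimide), O=S(=O)(N(c1ccccc1)S(=O)(=O)C(F)(F)F)C(F)(F)F
Why: Methoxide opens the aryl lactone by transesterification to the methyl ester and the more stable phenoxide, which is sulfonylated in the same flask (phenoxide triflation with a triflimide) before it can relactonise.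

Step 5
Reactants: 9 methyl 2-methyl-3-oxobutanoate
Product: 10 methyl (E)-3-methoxy-2-methylbut-2-enoate
Conditions: HC(OMe)3, H2SO4 (cat.), MeOH, 23 °C; then distillation
Reagents that add atoms: trimethyl orthoformate, COC(OC)OC
Why: Acid-catalysed ketalisation of the ketone and loss of methanol on distillation is the standard enol ether synthesis from β-keto esters, and the alkene geometry is immaterial because the β-carbon becomes tetrahedral during the later ring closure.

Step 6
Reactants: 10 methyl (E)-3-methoxy-2-methylbut-2-enoate
Product: 11 (E)-3-methoxy-2-methylbut-2-enoic acid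
Conditions: NaOH (2 M aq.), MeOH, 60 °C; then cold 1 M HCl to pH 3, 0 °C
Reagents that add atoms: sodium hydroxide, [Na+].[OH-]
Why: Saponification of the vinylogous carbonate ester, with cold and mild acidification so that the acid-labile enol ether is not hydrolysed to the decarboxylation-prone β-keto acid.

Step 7
Reactants: 8 methyl (R)-3-[2,4-bis(benzyloxy)-6-(trifluoromethylsulfonyloxy)-5-(trimethylsilyl)phenyl]hexanoate; 11 (E)-3-methoxy-2-methylbut-2-enoic acid
Product: 14 methyl (R)-3-[5,7-bis(benzyloxy)-2,3-dimethyl-4-oxo-4H-chromen-8-yl]hexanoate, via aryne 12 (not isolated), via ortho-acyl phenoxide 13 (not isolated)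
Conditions: 11 (1.5 equiv), CsF (5 equiv), THF, 125 °C, sealed tube; then TsOH·H2O (cat.), MeOH, 23 °C
Reagents that add atoms: none
Why: Proposed new method: fluoride attack at silicon expels triflate to give aryne 12, the cesium carboxylate of 11 adds through oxygen to the aryne carbon next to the side chain (future C8a), and the aryl anion at the future C4a, finding no proton source in hot THF, attacks the ester carbonyl through a four-membered alkoxide that collapses to the ortho-acyl phenoxide 13, a net insertion into the acid C–O bond. The closest known reaction type is the fluoride-mediated insertion of arynes into carboxylic acid C–O bonds, which with α,β-unsaturated acids continues by oxa-Michael addition to 4-chromanones and with arylpropiolic acids to flavones; the untested element is the β-methoxy acrylic acid, whose leaving group turns the conjugate addition into an addition–elimination. The pyranone ring closes by 6-endo-trig attack of the phenoxide on the methoxy-bearing β-carbon followed by E1cB loss of methoxide, and the acid finish converts any uncyclised enone into the same chromone. No stereocentre is formed, and the side-chain centre, which is not acidic, is untouched. The selectivity needed is regiochemical: the σ-withdrawing C5 benzyloxy group beside the future C4a distorts the aryne so that the nucleophile enters at the distal carbon and the charge develops next to oxygen, and this bias must outweigh the steric screening of that carbon by the sec-alkyl branch, whose ester is too poor a nucleophile to compete with carboxylate.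

Step 8
Reactants: 14 methyl (R)-3-[5,7-bis(benzyloxy)-2,3-dimethyl-4-oxo-4H-chromen-8-yl]hexanoate
Product: 15 methyl (3R)-3-[(2R,3S)-5,7-bis(benzyloxy)-2,3-dimethyl-4-oxo-3,4-dihydro-2H-chromen-8-yl]hexanoate
Conditions: [Ru(cod)(2-methylallyl)2] (5 mol %), 1,3-bis[1-(1-naphthyl)ethyl]-4,5-dihydroimidazolium tetrafluoroborate (single antipode, 10 mol %), KOt-Bu (10 mol %), n-hexane, 70 °C; then 14, H2 (100 bar), PhMe, 40 °C
Reagents that add atoms: none
Why: Proposed new method: the chiral bis(carbene) ruthenium hydride formed from [Ru(cod)(2-methylallyl)2] should deliver H2 in syn fashion to one face of the chromone C2=C3 bond, which gives the cis 2,3-dimethyl pair directly while the ligand antipode selects the face leading to 2R,3S and the remote side-chain centre exerts no bias; the closest known reaction type is the asymmetric hydrogenation of 2-substituted chromones and flavones with this catalyst family, the untested element being the C3 methyl group that makes the olefin tetrasubstituted.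

Step 9
Reactants: 15 methyl (3R)-3-[(2R,3S)-5,7-bis(benzyloxy)-2,3-dimethyl-4-oxo-3,4-dihydro-2H-chromen-8-yl]hexanoate
Product: 16 methyl (3R)-3-[(2R,3S)-5,7-dihydroxy-2,3-dimethyl-4-oxo-3,4-dihydro-2H-chromen-8-yl]hexanoate
Conditions: H2 (1 atm), 10% Pd/C, EtOAc, 23 °C
Reagents that add atoms: none
Why: Neutral hydrogenolysis of the two benzyl ethers leaves the donor-deactivated, hydrogen-bonded aryl ketone and the base-sensitive C3 centre untouched.

Step 10
Reactants: 17 2-methylbut-3-en-2-ol
Product: 18 tert-butyl 2-methylbut-3-en-2-yl carbonate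
Conditions: n-BuLi (1.0 equiv), THF, 0 °C; Boc2O, 0 → 23 °C; aq. NH4Cl
Reagents that add atoms: di-tert-butyl dicarbonate, CC(C)(C)OC(=O)OC(=O)OC(C)(C)C
Why: Acylation of the lithium alkoxide of the tertiary allylic alcohol with the dicarbonate is the routine preparation of this allylation reagent.

Step 11
Reactants: 16 methyl (3R)-3-[(2R,3S)-5,7-dihydroxy-2,3-dimethyl-4-oxo-3,4-dihydro-2H-chromen-8-yl]hexanoate; 18 tert-butyl 2-methylbut-3-en-2-yl carbonate
Product: 19 methyl (3R)-3-[(2R,3S)-5-hydroxy-2,3-dimethyl-7-[(2-methylbut-3-en-2-yl)oxy]-4-oxo-3,4-dihydro-2H-chromen-8-yl]hexanoate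
Conditions: Pd(PPh3)4 (5 mol %), 18 (1.2 equiv), THF, 0 °C
Reagents that add atoms: none
Why: Tsuji–Trost O-allylation, in which zerovalent palladium ionises the carbonate and the free C7 phenoxide (the C5 hydroxyl being tied up by chelation to the ketone) attacks the more substituted allyl terminus under kinetic control, the only base present being phenoxide, which is too weak to epimerise C3.

Step 12
Reactants: 19 methyl (3R)-3-[(2R,3S)-5-hydroxy-2,3-dimethyl-7-[(2-methylbut-3-en-2-yl)oxy]-4-oxo-3,4-dihydro-2H-chromen-8-yl]hexanoate
Product: 20 methyl (3R)-3-[(2R,3S)-5,7-dihydroxy-2,3-dimethyl-6-(3-methylbut-2-en-1-yl)-4-oxo-3,4-dihydro-2H-chromen-8-yl]hexanoate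
Conditions: PhMe, 110 °C
Reagents that add atoms: none
Why: Aromatic Claisen rearrangement of the 1,1-dimethylallyl ether can only end at C6, the single free ortho position (C8 is blocked), and the [3,3] shift inverts the allyl unit so that the linear prenyl group results after tautomerisation.

**Compound list**

1 | 3,5-bis(benzyloxy)phenol | Oc1cc(OCc2ccccc2)cc(OCc2ccccc2)c1 | starting material
2 | 3,5-bis(benzyloxy)-2-bromophenol | Oc1cc(OCc2ccccc2)cc(OCc2ccccc2)c1Br | intermediate
3 | [3,5-bis(benzyloxy)-2-bromophenoxy]trimethylsilane | C[Si](C)(C)Oc1cc(OCc2ccccc2)cc(OCc2ccccc2)c1Br | intermediate (not isolated)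
4 | 3,5-bis(benzyloxy)-2-(trimethylsilyl)phenol | C[Si](C)(C)c1c(O)cc(OCc2ccccc2)cc1OCc1ccccc1 | intermediate
5 | (E)-hex-2-enal | CCC/C=C/C=O | starting material
6 | (4R)-5,7-bis(benzyloxy)-4-propyl-8-(trimethylsilyl)-3,4-dihydro-2H-chromen-2-one | CCC[C@@H]1CC(=O)Oc2c1c(OCc1ccccc1)cc(OCc1ccccc1)c2[Si](C)(C)C | intermediate
7 | sodium phenoxide of methyl (R)-3-[2,4-bis(benzyloxy)-6-hydroxy-5-(trimethylsilyl)phenyl]hexanoate | CCC[C@H](CC(=O)OC)c1c(OCc2ccccc2)cc(OCc2ccccc2)c([Si](C)(C)C)c1[O-].[Na+] | intermediate (not isolated)
8 | methyl (R)-3-[2,4-bis(benzyloxy)-6-(trifluoromethylsulfonyloxy)-5-(trimethylsilyl)phenyl]hexanoate | CCC[C@H](CC(=O)OC)c1c(OCc2ccccc2)cc(OCc2ccccc2)c([Si](C)(C)C)c1OS(=O)(=O)C(F)(F)F | intermediate (key-step precursor)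
9 | methyl 2-methyl-3-oxobutanoate | COC(=O)C(C)C(C)=O | starting material
10 | methyl (E)-3-methoxy-2-methylbut-2-enoate | CO/C(C)=C(C)/C(=O)OC | intermediate
11 | (E)-3-methoxy-2-methylbut-2-enoic acid | CO/C(C)=C(C)/C(=O)O | intermediate (key-step precursor)
12 | methyl (R)-3-[2,4-bis(benzyloxy)-5,6-didehydrophenyl]hexanoate (aryne) | CCC[C@H](CC(=O)OC)C1=C(OCc2ccccc2)C=C(OCc2ccccc2)C#C1 | intermediate (not isolated)
13 | methyl (R)-3-[2,4-bis(benzyloxy)-6-hydroxy-5-[(E)-3-methoxy-2-methylbut-2-enoyl]phenyl]hexanoate (present as its cesium phenoxide) | CCC[C@H](CC(=O)OC)c1c(OCc2ccccc2)cc(OCc2ccccc2)c(C(=O)/C(C)=C(C)/OC)c1O | intermediate (not isolated)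
14 | methyl (R)-3-[5,7-bis(benzyloxy)-2,3-dimethyl-4-oxo-4H-chromen-8-yl]hexanoate | CCC[C@H](CC(=O)OC)c1c(OCc2ccccc2)cc(OCc2ccccc2)c2c1OC(C)=C(C)C2=O | intermediate (key-step product)
15 | methyl (3R)-3-[(2R,3S)-5,7-bis(benzyloxy)-2,3-dimethyl-4-oxo-3,4-dihydro-2H-chromen-8-yl]hexanoate | CCC[C@H](CC(=O)OC)c1c(OCc2ccccc2)cc(OCc2ccccc2)c2c1O[C@H](C)[C@H](C)C2=O | intermediate
16 | methyl (3R)-3-[(2R,3S)-5,7-dihydroxy-2,3-dimethyl-4-oxo-3,4-dihydro-2H-chromen-8-yl]hexanoate | CCC[C@H](CC(=O)OC)c1c(O)cc(O)c2c1O[C@H](C)[C@H](C)C2=O | intermediate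
17 | 2-methylbut-3-en-2-ol | C=CC(C)(C)O | starting material
18 | tert-butyl 2-methylbut-3-en-2-yl carbonate | C=CC(C)(C)OC(=O)OC(C)(C)C | intermediate
19 | methyl (3R)-3-[(2R,3S)-5-hydroxy-2,3-dimethyl-7-[(2-methylbut-3-en-2-yl)oxy]-4-oxo-3,4-dihydro-2H-chromen-8-yl]hexanoate | CCC[C@H](CC(=O)OC)c1c(OC(C)(C)C=C)cc(O)c2c1O[C@H](C)[C@H](C)C2=O | intermediate
20 | methyl (3R)-3-[(2R,3S)-5,7-dihydroxy-2,3-dimethyl-6-(3-methylbut-2-en-1-yl)-4-oxo-3,4-dihydro-2H-chromen-8-yl]hexanoate | CCC[C@H](CC(=O)OC)c1c(O)c(CC=C(C)C)c(O)c2c1O[C@H](C)[C@H](C)C2=O | target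

**Counts**

Total steps: 12. Longest linear sequence: 9 (steps 1, 2, 3, 4, 7, 8, 9, 11, 12).

**Steps most likely to fail**

(a) Step 7. The aryl anion may be protonated before it reaches the hindered, electron-rich acyl carbon, which stops the sequence at the O-aryl ester. The carboxylate may also enter at the wrong aryne carbon, or the addition–elimination closure may stall. The fallback keeps the aryne but closes the pyranone ring by classical means. Setting out from 8, the same fluoride conditions with propanoic acid (a plain aliphatic acid, the established substrate class for the C–O insertion) should give methyl (R)-3-[2,4-bis(benzyloxy)-6-hydroxy-5-propanoylphenyl]hexanoate F1. Kostanecki–Robinson acylation and cyclodehydration of F1 (Ac2O, NaOAc, 140 °C) would then rejoin the route at 14.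

(b) Step 8. The tetrasubstituted olefin may turn over slowly, the C4 ketone may be over-reduced, or the two faces may be poorly discriminated. The fallback gives up catalyst control. Setting out from 14, heterogeneous hydrogenation (H2 at raised pressure, Pd/C, EtOAc) adds hydrogen syn without facial preference and removes both benzyl groups in the same operation. It should give 16 together with its cis isomer methyl (3R)-3-[(2S,3R)-5,7-dihydroxy-2,3-dimethyl-4-oxo-3,4-dihydro-2H-chromen-8-yl]hexanoate F2. The two are diastereomers and would be separated by preparative HPLC on a chiral stationary phase, and the route resumes at 16 with step 9 no longer needed.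

(c) Step 3. The hindered phenol may stop at the O-acyl stage. Base-induced γ-deprotonation of the enolisable acyl azolium, or attack at the silylated ortho carbon with loss of silicon, may divert material, and the β-alkyl enal may be discriminated poorly. The fallback changes the activation mode from acyl azolium to iminium. Setting out from 4, Friedel–Crafts alkylation and hemiacetalisation with 5 under 2-[diphenyl(trimethylsilyloxy)methyl]pyrrolidine catalysis (single antipode, 20 mol %, PhMe, 0 °C) should give (4R)-5,7-bis(benzyloxy)-4-propyl-8-(trimethylsilyl)-3,4-dihydro-2H-chromen-2-ol F3 as an anomer mixture. Neutral lactol oxidation of F3 with Ag2CO3 on Celite (PhMe, reflux) would return to the route at 6.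

**Further compounds**

F1 | step 7 | methyl (R)-3-[2,4-bis(benzyloxy)-6-hydroxy-5-propanoylphenyl]hexanoate | CCC[C@H](CC(=O)OC)c1c(OCc2ccccc2)cc(OCc2ccccc2)c(C(=O)CC)c1O
F2 | step 8 | methyl (3R)-3-[(2S,3R)-5,7-dihydroxy-2,3-dimethyl-4-oxo-3,4-dihydro-2H-chromen-8-yl]hexanoate | CCC[C@H](CC(=O)OC)c1c(O)cc(O)c2c1O[C@@H](C)[C@@H](C)C2=O
F3 | step 3 | (4R)-5,7-bis(benzyloxy)-4-propyl-8-(trimethylsilyl)-3,4-dihydro-2H-chromen-2-ol | CCC[C@@H]1CC(O)Oc2c1c(OCc1ccccc1)cc(OCc1ccccc1)c2[Si](C)(C)C
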